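The route rests on disconnecting the C4–O and C5–O bonds of the cis-diol back to an alkene, so that the whole carbocycle (C1–C6, C7 and the C3 and C6 oxygens) comes from a para-methoxyphenol by oxidative dearomatization. The key step is a catalytic osmylation that exploits the C4=C5 alkene of the cyclohexa-1,4-diene ring, flanked by the silylated C6 carbinol and the symmetric C3 dimethyl ketal: in one operation it sets C4 and C5, cis to each other and trans to O6. Its precursor is the (6R)-silyl ether of the quinone-monoketal-derived dienol carrying the C7 benzoate; C6 itself comes from a catalyst-controlled ketone reduction, and C3 later from a hydroxyl-directed reduction.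

Key step: step 6

Remark: ring atoms keep the numbering of the target throughout (C1 bears C7, C2 is the vinylic CH, C3–C6 bear oxygen); "lower face" means the face of the C6 oxygen, "upper face" the opposite one.

Step 1
Reactants: 1 2-hydroxy-5-methoxybenzaldehyde
Product: 2 2-(hydroxymethyl)-4-methoxyphenol
Conditions: NaBH4, MeOH, 0 °C
Reagents that add atoms: none
Why: Borohydride reduction of an aryl aldehyde to the benzylic alcohol is chemoselective and creates no stereocentre.

Step 2
Reactants: 2 2-(hydroxymethyl)-4-methoxyphenol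
Product: 3 2-(hydroxymethyl)-4,4-dimethoxycyclohexa-2,5-dien-1-one
Conditions: PhI(OAc)2 (1.1 equiv), MeOH, 0 °C
Reagents that add atoms: methanol, CO
Why: Oxidative dearomatization of a para-methoxyphenol by trivalent iodine: after ligand exchange at iodine, methanol adds at the methoxy-bearing para carbon as iodobenzene leaves, giving the para-quinone monoketal, and doing this before any acylation avoids having to tell the phenol from the benzylic hydroxyl.

Step 3
Reactants: 3 2-(hydroxymethyl)-4,4-dimethoxycyclohexa-2,5-dien-1-one; 4 benzoyl chloride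
Product: 5 (3,3-dimethoxy-6-oxocyclohexa-1,4-dien-1-yl)methyl benzoate
Conditions: BzCl (1.1 equiv), Et3N, DMAP (5 mol %), CH2Cl2, 0 °C
Reagents that add atoms: benzoyl chloride (4), O=C(Cl)c1ccccc1
Why: DMAP-catalysed O-acylation of the only hydroxyl group left, in a mildly basic medium that the dienone and the ketal tolerate.

Step 4
Reactants: 5 (3,3-dimethoxy-6-oxocyclohexa-1,4-dien-1-yl)methyl benzoate
Product: 6 [(6R)-6-hydroxy-3,3-dimethoxycyclohexa-1,4-dien-1-yl]methyl benzoate
Conditions: (S)-1-methyl-3,3-diphenyltetrahydro-1H,3H-pyrrolo[1,2-c][1,3,2]oxazaborole ((S)-Me-CBS, 15 mol %), BH3·SMe2, THF, −30 °C; aq NaHCO3 work-up, used crude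
Reagents that add atoms: none
Why: Corey–Bakshi–Shibata reduction, in which borane held on the oxazaborolidine nitrogen delivers hydride to the ketone bound with its larger flank (C1, carrying the benzoyloxymethyl group) away from the catalyst and its smaller flank (unsubstituted C5) toward it, so that the (S)-catalyst should give the (6R)-alcohol as it does with 2-substituted cyclohexenones, by 1,2-reduction only and without touching the ester.

Step 5
Reactants: 6 [(6R)-6-hydroxy-3,3-dimethoxycyclohexa-1,4-dien-1-yl]methyl benzoate
Product: 7 [(6R)-6-[(tert-butyldimethylsilyl)oxy]-3,3-dimethoxycyclohexa-1,4-dien-1-yl]methyl benzoate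
Conditions: TBSCl, imidazole, DMF, 0 °C → rt
Reagents that add atoms: tert-butyldimethylsilyl chloride, CC(C)(C)[Si](C)(C)Cl
Why: Imidazole-mediated O-silylation of the secondary allylic alcohol runs under basic conditions, which keep the acid-labile dienol ketal from ionizing and aromatizing and leave C6 untouched.

Step 6
Reactants: 7 [(6R)-6-[(tert-butyldimethylsilyl)oxy]-3,3-dimethoxycyclohexa-1,4-dien-1-yl]methyl benzoate
Product: 8 [(4R,5S,6S)-6-[(tert-butyldimethylsilyl)oxy]-4,5-dihydroxy-3,3-dimethoxycyclohex-1-en-1-yl]methyl benzoate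
Conditions: OsO4 (3 mol %), NMO (1.2 equiv), acetone/H2O (5:1), 0 °C → rt
Reagents that add atoms: osmium tetroxide, O=[Os](=O)(=O)=O; N-methylmorpholine N-oxide, C[N+]1([O-])CCOCC1; water, O
Why: Osmium tetroxide adds to C4=C5 by a concerted suprafacial [3+2] cycloaddition, the glycolate of hexavalent osmium is hydrolysed, and the N-oxide returns the metal to the octavalent state (Upjohn dihydroxylation). The closest known reaction type is the catalytic osmylation of cyclic allylic ethers, which takes place on the face opposite the allylic oxygen. No ring is closed; two C–O bonds are formed. Suprafacial addition makes the C4 and C5 oxygens cis, and the face is fixed by the C6 stereocentre: allylic 1,2-strain with the C1 side chain holds the bulky silyloxy group pseudoaxial over the lower face next to C5, while the C3 ketal has two identical methoxy groups and exerts no opposing bias, so both oxygens should enter from the upper face (4R,5S). The step needs site selectivity for C4=C5 over C1=C2, which rests on C1=C2 being trisubstituted, crowded by the ketal carbon and the benzoyloxymethyl group, and inductively poorer (three oxygenated allylic carbons against two). Little more than one equivalent of N-oxide limits a second dihydroxylation, and the slightly basic medium protects the dienyl ketal from aromatization.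

Step 7
Reactants: 8 [(4R,5S,6S)-6-[(tert-butyldimethylsilyl)oxy]-4,5-dihydroxy-3,3-dimethoxycyclohex-1-en-1-yl]methyl benzoate
Product: 9 [(4R,5S,6S)-6-[(tert-butyldimethylsilyl)oxy]-4,5-dihydroxy-3-oxocyclohex-1-en-1-yl]methyl benzoate
Conditions: oxalic acid (10 mol %), THF/H2O (4:1), 0 °C → rt
Reagents that add atoms: water, O
Why: Acid-catalysed hydrolysis of the allylic dimethyl ketal through its allyl-stabilized oxocarbenium ion unveils the C3 enone conjugated with C1=C2, under conditions mild enough for the secondary silyl ether, the benzoate and the three stereocentres.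

Step 8
Reactants: 9 [(4R,5S,6S)-6-[(tert-butyldimethylsilyl)oxy]-4,5-dihydroxy-3-oxocyclohex-1-en-1-yl]methyl benzoate
Product: 10 [(3R,4S,5S,6S)-6-[(tert-butyldimethylsilyl)oxy]-3,4,5-trihydroxycyclohex-1-en-1-yl]methyl benzoate
Conditions: Me4NBH(OAc)3 (5 equiv), MeCN/AcOH (1:1), −30 °C → −20 °C; aq sodium potassium tartrate
Reagents that add atoms: none
Why: Evans–Saksena hydroxyl-directed reduction: acetate exchange binds boron to the C5 (or C4) hydroxyl on the upper face and the hydride is passed intramolecularly to the same face of the C3 carbonyl, so the new hydroxyl should sit on the lower face, 1,3-anti to O5 and trans to O4 (3R), while the weak reagent leaves the ester and the alkene alone.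

Step 9
Reactants: 10 [(3R,4S,5S,6S)-6-[(tert-butyldimethylsilyl)oxy]-3,4,5-trihydroxycyclohex-1-en-1-yl]methyl benzoate; 11 trimethyl orthobenzoate
Product: 13 [(3R,4S,5S,6S)-5-(benzoyloxy)-6-[(tert-butyldimethylsilyl)oxy]-3,4-dihydroxycyclohex-1-en-1-yl]methyl benzoate, via cyclic O4/O5 methyl orthobenzoate 12 (not isolated)
Conditions: PhC(OMe)3 (1.5 equiv), CSA (5 mol %), CH2Cl2, rt; then AcOH/H2O (4:1), rt
Reagents that add atoms: trimethyl orthobenzoate (11), COC(OC)(OC)c1ccccc1; water, O
Why: Orthoester exchange closes a 2-methoxy-2-phenyl-1,3-dioxolane only across the cis C4/C5 diol, and acid hydrolysis of such a cis-fused orthoester places the ester on the axial oxygen, expected to be O5 because allylic 1,2-strain keeps the C6 silyloxy group pseudoaxial and its trans neighbour O5 axial; no stereocentre changes.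

Step 10
Reactants: 13 [(3R,4S,5S,6S)-5-(benzoyloxy)-6-[(tert-butyldimethylsilyl)oxy]-3,4-dihydroxycyclohex-1-en-1-yl]methyl benzoate
Product: 14 [(3R,4S,5R,6S)-5-(benzoyloxy)-3,4,6-trihydroxycyclohex-1-en-1-yl]methyl benzoate
Conditions: HF·pyridine, pyridine, THF, 0 °C → rt
Reagents that add atoms: none
Why: Fluoride-driven desilylation in a buffered, weakly acidic medium, chosen instead of basic fluoride sources so that neither benzoate migrates to a neighbouring free hydroxyl.

Compound list

1 | 2-hydroxy-5-methoxybenzaldehyde | COc1ccc(O)c(C=O)c1 | starting material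
2 | 2-(hydroxymethyl)-4-methoxyphenol | COc1ccc(O)c(CO)c1 | intermediate
3 | 2-(hydroxymethyl)-4,4-dimethoxycyclohexa-2,5-dien-1-one | COC1(OC)C=CC(=O)C(CO)=C1 | intermediate
4 | benzoyl chloride | O=C(Cl)c1ccccc1 | starting material
5 | (3,3-dimethoxy-6-oxocyclohexa-1,4-dien-1-yl)methyl benzoate | O=C(OCC1=CC(OC)(OC)C=CC1=O)c1ccccc1 | intermediate
6 | [(6R)-6-hydroxy-3,3-dimethoxycyclohexa-1,4-dien-1-yl]methyl benzoate | O=C(OCC1=CC(OC)(OC)C=C[C@H]1O)c1ccccc1 | intermediate
7 | [(6R)-6-[(tert-butyldimethylsilyl)oxy]-3,3-dimethoxycyclohexa-1,4-dien-1-yl]methyl benzoate (key-step precursor) | O=C(OCC1=CC(OC)(OC)C=C[C@H]1O[Si](C)(C)C(C)(C)C)c1ccccc1 | intermediate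
8 | [(4R,5S,6S)-6-[(tert-butyldimethylsilyl)oxy]-4,5-dihydroxy-3,3-dimethoxycyclohex-1-en-1-yl]methyl benzoate (key-step product; O4 and O5 cis, both trans to O6) | O=C(OCC1=CC(OC)(OC)[C@H](O)[C@H](O)[C@H]1O[Si](C)(C)C(C)(C)C)c1ccccc1 | intermediate
9 | [(4R,5S,6S)-6-[(tert-butyldimethylsilyl)oxy]-4,5-dihydroxy-3-oxocyclohex-1-en-1-yl]methyl benzoate | O=C(OCC1=CC(=O)[C@H](O)[C@H](O)[C@H]1O[Si](C)(C)C(C)(C)C)c1ccccc1 | intermediate
10 | [(3R,4S,5S,6S)-6-[(tert-butyldimethylsilyl)oxy]-3,4,5-trihydroxycyclohex-1-en-1-yl]methyl benzoate | O=C(OCC1=C[C@@H](O)[C@H](O)[C@H](O)[C@H]1O[Si](C)(C)C(C)(C)C)c1ccccc1 | intermediate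
11 | trimethyl orthobenzoate | COC(OC)(OC)c1ccccc1 | starting material
12 | cyclic O4/O5 methyl orthobenzoate of 10: cis-fused 2-methoxy-2-phenyl-1,3-dioxolane across C4 and C5 (either configuration at the orthoester carbon), C3 hydroxyl free, C6 silyl ether and C7 benzoate kept | O=C(OCC1=C[C@@H](O)[C@@H]2OC(OC)(c3ccccc3)O[C@@H]2[C@H]1O[Si](C)(C)C(C)(C)C)c1ccccc1 | intermediate (not isolated)
13 | [(3R,4S,5S,6S)-5-(benzoyloxy)-6-[(tert-butyldimethylsilyl)oxy]-3,4-dihydroxycyclohex-1-en-1-yl]methyl benzoate | O=C(OCC1=C[C@@H](O)[C@H](O)[C@H](OC(=O)c2ccccc2)[C@H]1O[Si](C)(C)C(C)(C)C)c1ccccc1 | intermediate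
14 | [(3R,4S,5R,6S)-5-(benzoyloxy)-3,4,6-trihydroxycyclohex-1-en-1-yl]methyl benzoate | O=C(OCC1=C[C@@H](O)[C@H](O)[C@H](OC(=O)c2ccccc2)[C@H]1O)c1ccccc1 | target

Total step count: 10. Longest linear sequence: 10 steps (1 → 14).

Steps most likely to fail

Step 6. The osmylation may lose site selectivity (attack on C1=C2, or a second dihydroxylation of 8). The fallback switches the competing alkene off electronically instead of relying on sterics. It sets out from 7: K2CO3 in MeOH would remove the benzoate to give the allylic alcohol [(6R)-6-[(tert-butyldimethylsilyl)oxy]-3,3-dimethoxycyclohexa-1,4-dien-1-yl]methanol F1. MnO2 in CH2Cl2 would oxidize it to the enal (6R)-6-[(tert-butyldimethylsilyl)oxy]-3,3-dimethoxycyclohexa-1,4-diene-1-carbaldehyde F2, whose C1=C2 bond is conjugated to the aldehyde and therefore a poor partner for OsO4. OsO4/NMO should then dihydroxylate only C4=C5, again opposite the silyloxy group, to give (4R,5S,6S)-6-[(tert-butyldimethylsilyl)oxy]-4,5-dihydroxy-3,3-dimethoxycyclohex-1-ene-1-carbaldehyde F3. NaBH4 with CeCl3·7H2O in MeOH at −40 °C (Luche reduction) would return the primary allylic alcohol [(4R,5S,6S)-6-[(tert-butyldimethylsilyl)oxy]-4,5-dihydroxy-3,3-dimethoxycyclohex-1-en-1-yl]methanol F4. Benzoyl chloride 4 with 2,4,6-collidine in CH2Cl2 at −40 °C should acylate only the primary hydroxyl, which brings the sequence back to 8.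

Step 4. The oxazaborolidine may not distinguish the two alkenyl flanks of the ketone well enough (low enantiofacial selectivity), or the dienol may aromatize during work-up. The fallback obtains the stereocentre by enzymatic resolution and sets out from 5. NaBH4 with CeCl3·7H2O in MeOH at −78 °C would give the racemic dienol [(6RS)-6-hydroxy-3,3-dimethoxycyclohexa-1,4-dien-1-yl]methyl benzoate F5. Ac2O, Et3N and DMAP would convert it into the racemic acetate [(6RS)-6-(acetyloxy)-3,3-dimethoxycyclohexa-1,4-dien-1-yl]methyl benzoate F6. Burkholderia cepacia lipase with n-butanol in tert-butyl methyl ether (neutral, non-aqueous) is expected to transesterify only the (6R)-acetate, following the usual empirical size model for lipases with C1 as the large and C5 as the medium flank. This releases the (6R)-alcohol 6, where the route is rejoined; the unreacted (6S)-acetate is removed by chromatography on base-washed silica, and the primary benzoate is a poor lipase substrate.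

Step 9. The orthoester may open toward O4, or acid may promote acyl migration, so that the benzoate ends up on the wrong oxygen. The fallback replaces the orthoester rearrangement by direct, catalyst-controlled acylation and sets out from 10: 2-aminoethyl diphenylborinate (10 mol %), benzoyl chloride 4 and i-Pr2NEt in MeCN at rt. The borinate binds the cis C4/C5 diol and passes the acyl group to its equatorial oxygen, the opposite intrinsic preference to the orthoester opening. If O5 turns out not to be axial, this method should therefore give 13 directly, where the route is rejoined; no new compound is made.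

Further compounds

F1 | step 6 | [(6R)-6-[(tert-butyldimethylsilyl)oxy]-3,3-dimethoxycyclohexa-1,4-dien-1-yl]methanol | OCC1=CC(OC)(OC)C=C[C@H]1O[Si](C)(C)C(C)(C)C
F2 | step 6 | (6R)-6-[(tert-butyldimethylsilyl)oxy]-3,3-dimethoxycyclohexa-1,4-diene-1-carbaldehyde | O=CC1=CC(OC)(OC)C=C[C@H]1O[Si](C)(C)C(C)(C)C
F3 | step 6 | (4R,5S,6S)-6-[(tert-butyldimethylsilyl)oxy]-4,5-dihydroxy-3,3-dimethoxycyclohex-1-ene-1-carbaldehyde | O=CC1=CC(OC)(OC)[C@H](O)[C@H](O)[C@H]1O[Si](C)(C)C(C)(C)C
F4 | step 6 | [(4R,5S,6S)-6-[(tert-butyldimethylsilyl)oxy]-4,5-dihydroxy-3,3-dimethoxycyclohex-1-en-1-yl]methanol | OCC1=CC(OC)(OC)[C@H](O)[C@H](O)[C@H]1O[Si](C)(C)C(C)(C)C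
F5 | step 4 | [(6RS)-6-hydroxy-3,3-dimethoxycyclohexa-1,4-dien-1-yl]methyl benzoate (racemate) | O=C(OCC1=CC(OC)(OC)C=CC1O)c1ccccc1
F6 | step 4 | [(6RS)-6-(acetyloxy)-3,3-dimethoxycyclohexa-1,4-dien-1-yl]methyl benzoate (racemate) | CC(=O)OC1C=CC(OC)(OC)C=C1COC(=O)c1ccccc1
F0 | step 9 | none | none
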